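**Plan** (daucane numbering: C1 = angular-methyl carbon, C2, C3, C4 = isopropyl carbinol, C5 = ring-fusion CH, C6 = ester carbon, C7, C8 = methyl-bearing carbon, C9, C10)
1. Retrosynthesis removes the epoxide oxygen and the anisate C6–O bond, then the isopropyl group, then cuts C3–C4 (hydroacylation) and finally C5–C6 and C8–C9.
2. Enabling feature: C4 hangs on C5 and is joined to C9 through the arc C5–C1–C10–C9 of the seven-membered ring, so a temporary C4–C9 bond turns this arc into a cyclopentanone whose two α-carbons are C9 and C5.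
3. Crotonaldehyde (C6–C7–C8 plus methyl) is laid across these α-carbons (C9–C8 Michael, C5–C6 aldol) to give a bicyclo[3.2.1]octan-8-one; cutting C4–C9 then releases the cycloheptane with C4 as an ester on C5.
4. Ring order forward: cyclopentanone (quaternary C1) → bridged bicycle → cycloheptane → five-membered ring of the target (C3–C4) → C8=C9 → epoxide.
5. Stereochemistry: C1 from a copper-catalysed asymmetric conjugate addition; C5 from the chiral-base-controlled face of the Michael step; C4 from α-face addition of isopropyl anti to the C6 substituent.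
6. C6 is set β by the aldol and inverted to α in the Mitsunobu esterification; the epoxide comes from α-face attack anti to the β angular methyl.

Key step: step 3

Assumption: the ligand antipode in step 1 is the one that gives the drawn sense of induction; if the sense is opposite, the antipode would be used with no other change. The cinchona pseudoenantiomer in step 3 is chosen so that the drawn adduct is formed.

**Step 1**
Reactants: 1 3-methylcyclopent-2-en-1-one
Product: 2 (R)-3-ethenyl-3-methylcyclopentan-1-one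
Conditions: Me2Al(CH=CH2) (pre-formed solution), copper thiophene-2-carboxylate Cu(O2C-C4H3S) 10 mol %, chiral diarylphosphinamine ligand (SimplePhos type) 11 mol %, Et2O, −30 °C; aq. HCl
Reagents that add atoms: dimethyl(vinyl)aluminium, C=C[Al](C)C
Why: Copper-catalysed asymmetric conjugate addition of an alkenylalane to a β-substituted cyclic enone, in which the ligand should direct vinyl to the Re face of C3 and so set the quaternary carbon (future C1) as R.

**Step 2**
Reactants: 2 (R)-3-ethenyl-3-methylcyclopentan-1-one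
Product: 3 (4S)-4-ethenyl-4-methyl-2-(phenylsulfonyl)cyclopentan-1-one (epimers/enol at C2)
Conditions: LDA (2.1 equiv), THF, −78 °C; PhSO2F, −78 °C to 0 °C; H2O
Reagents that add atoms: benzenesulfonyl fluoride, O=S(=O)(F)c1ccccc1
Why: Kinetic enolate sulfonylation, in which LDA should remove the α-proton remote from the quaternary carbon and the second equivalent of base takes up the acidic β-keto sulfone proton; the new centre is enolisable and of no consequence.

**Step 3**
Reactants: 3 (4S)-4-ethenyl-4-methyl-2-(phenylsulfonyl)cyclopentan-1-one, 4 (E)-but-2-enal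
Product: 7 methyl (1S,2S,5R,7R)-2-ethenyl-7-hydroxy-2,5-dimethyl-4-(phenylsulfonyl)cycloheptane-1-carboxylate (epimers at C4), via Michael adduct 5 (not isolated), via bicyclic ketol 6 (not isolated)
Conditions: 9-O-benzylcupreine or 9-O-benzylcupreidine (10 mol %, the pseudoenantiomer matched to the required configuration of 5), CH2Cl2, −20 °C; then MeOH, K2CO3 (0.5 equiv), 0 °C to rt
Reagents that add atoms: methanol, CO
Why: The sulfonyl-stabilised enolate carbon (C9) adds to the β-carbon of the enal (C8) to give 5, the only remaining enolisable α-carbon (C5) then adds to the aldehyde (C6) to give the bridged ketol 6, and methoxide adds to the strained bridging ketone (C4) and cleaves C4–C9 in a retro-Claisen step that leaves the cycloheptane with C4 as the ester on C5. The closest known reaction type is the MARDi cascade (Michael addition, aldol, retro-Dieckmann) of α-activated cyclopentanones with enals, here with the Michael stage under bifunctional cinchona base catalysis. The only ring closed directly is the six-membered ring of 6, by a 6-(enolexo)-exo-trig aldol; the seven-membered ring arises when the one-carbon bridge is cut, not by a direct seven-ring closure. The catalyst should deliver the enal to the enolate face cis to the vinyl group (C9), which fixes C5 because the three-carbon bridge must span one face, and should place the C8 methyl equatorial on the chair of 6. The C6 hydroxyl should sit axial, syn to the bridging carbonyl, through a chelated or hydrogen-bonded aldol that avoids the endo vinyl group. The step needs Michael attack at C9 and not C5 (only C9 is doubly activated), cleavage of C4–C9 and not C4–C5 (only the C9 carbanion is stabilised), and survival of the β-hydroxy ester (mild carbonate at low temperature).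

**Step 4**
Reactants: 7 methyl (1S,2S,5R,7R)-2-ethenyl-7-hydroxy-2,5-dimethyl-4-(phenylsulfonyl)cycloheptane-1-carboxylate
Product: 8 methyl (1S,2S,5R,7R)-7-[(tert-butyldimethylsilyl)oxy]-2-ethenyl-2,5-dimethyl-4-(phenylsulfonyl)cycloheptane-1-carboxylate
Conditions: TBSOTf, 2,6-lutidine, CH2Cl2, −78 °C to 0 °C
Reagents that add atoms: tert-butyldimethylsilyl triflate, CC(C)(C)[Si](C)(C)OS(=O)(=O)C(F)(F)F
Why: Silylation of a hindered secondary alcohol with a silyl triflate, which blocks retro-aldol and β-elimination pathways in the carbonyl steps that follow.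

**Step 5**
Reactants: 8 methyl (1S,2S,5R,7R)-7-[(tert-butyldimethylsilyl)oxy]-2-ethenyl-2,5-dimethyl-4-(phenylsulfonyl)cycloheptane-1-carboxylate
Product: 9 (1S,2S,5R,7R)-7-[(tert-butyldimethylsilyl)oxy]-2-ethenyl-2,5-dimethyl-4-(phenylsulfonyl)cycloheptane-1-carbaldehyde
Conditions: i-Bu2AlH (1.1 equiv), CH2Cl2, −78 °C; Rochelle salt
Reagents that add atoms: none
Why: Partial reduction of a methyl ester to the aldehyde through a tetrahedral aluminate that is stable at −78 °C; sulfone, silyl ether and alkene are inert and the base-free conditions should keep C5 intact.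

**Step 6**
Reactants: 9 (1S,2S,5R,7R)-7-[(tert-butyldimethylsilyl)oxy]-2-ethenyl-2,5-dimethyl-4-(phenylsulfonyl)cycloheptane-1-carbaldehyde
Product: 10 (3aR,6R,8R,8aS)-8-[(tert-butyldimethylsilyl)oxy]-3a,6-dimethyl-5-(phenylsulfonyl)octahydroazulen-1(2H)-one (trans-fused; epimers at C5 of the azulene)
Conditions: [Rh(nbd)(dppe)]BF4 (5 mol %, activated with H2), CH2Cl2, rt
Reagents that add atoms: none
Why: Rhodium-catalysed intramolecular hydroacylation of a 3,3-disubstituted 4-pentenal (aldehyde C–H insertion, alkene insertion, reductive elimination) should close the cyclopentanone by forming C3–C4, and the trans ring fusion follows from the trans aldehyde and vinyl groups of 9.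

**Step 7**
Reactants: 10 (3aR,6R,8R,8aS)-8-[(tert-butyldimethylsilyl)oxy]-3a,6-dimethyl-5-(phenylsulfonyl)octahydroazulen-1(2H)-one
Product: 11 6β-[(tert-butyldimethylsilyl)oxy]-9ξ-(phenylsulfonyl)-5αH,8βH-daucan-4β-ol
Conditions: i-PrMgCl, LaCl3·2LiCl (0.3 equiv), THF, 0 °C
Reagents that add atoms: isopropylmagnesium chloride, CC(C)[Mg]Cl
Why: Lanthanide-promoted Grignard 1,2-addition, which suppresses enolisation and reduction; isopropyl should attack the α face of the cyclopentanone, anti to the C6 branch on the adjacent carbon, and so set C4 with a β hydroxyl.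

**Step 8**
Reactants: 11 6β-[(tert-butyldimethylsilyl)oxy]-9ξ-(phenylsulfonyl)-5αH,8βH-daucan-4β-ol
Product: 12 6β-[(tert-butyldimethylsilyl)oxy]-4β-hydroxy-5αH,8βH-daucan-9-one
Conditions: n-BuLi (2.2 equiv), THF, −78 °C; Me3SiOOSiMe3, −78 °C to rt; H2O
Reagents that add atoms: bis(trimethylsilyl) peroxide, C[Si](C)(C)OO[Si](C)(C)C
Why: Oxidative desulfonylation, in which the α-sulfonyl carbanion is oxygenated by the silyl peroxide and the resulting α-siloxy sulfone collapses to the ketone with loss of sulfinate.

**Step 9**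
Reactants: 12 6β-[(tert-butyldimethylsilyl)oxy]-4β-hydroxy-5αH,8βH-daucan-9-one
Product: 13 6β-[(tert-butyldimethylsilyl)oxy]-4β-hydroxy-5αH-dauc-8-en-9-yl trifluoromethanesulfonate
Conditions: KH (3 equiv), THF, rt (equilibration); PhNTf2, 0 °C
Reagents that add atoms: N-phenylbis(trifluoromethanesulfonimide), O=S(=O)(N(c1ccccc1)S(=O)(=O)C(F)(F)F)C(F)(F)F
Why: O-triflation of the thermodynamic potassium enolate, which should be the more substituted C8 enolate because the alternative C10 enolate is less substituted and flanked by the quaternary C1; the C8 stereocentre is erased.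

**Step 10**
Reactants: 13 6β-[(tert-butyldimethylsilyl)oxy]-4β-hydroxy-5αH-dauc-8-en-9-yl trifluoromethanesulfonate
Product: 14 6β-[(tert-butyldimethylsilyl)oxy]-5αH-dauc-8-en-4β-ol
Conditions: Pd(OAc)2 (5 mol %), PPh3, n-Bu3N, HCO2H, DMF, 60 °C
Reagents that add atoms: none
Why: Palladium-catalysed formate reduction of an enol triflate (oxidative addition, formate to hydride with loss of CO2, reductive elimination), which places the alkene exactly where the triflate was.

**Step 11**
Reactants: 14 6β-[(tert-butyldimethylsilyl)oxy]-5αH-dauc-8-en-4β-ol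
Product: 15 5αH-dauc-8-ene-4β,6β-diol (6-epi-jaeschkeanadiol)
Conditions: Bu4NF, THF, rt
Reagents that add atoms: none
Why: Fluoride-induced desilylation of a secondary silyl ether, driven by the Si–F bond strength, with no stereocentre touched.

**Step 12**
Reactants: 15 5αH-dauc-8-ene-4β,6β-diol, 16 4-methoxybenzoic acid
Product: 17 4β-hydroxy-5αH-dauc-8-en-6α-yl 4-methoxybenzoate, i.e. (3R,3aS,4S,8aR)-3-hydroxy-6,8a-dimethyl-3-(propan-2-yl)-1,2,3,3a,4,5,8,8a-octahydroazulen-4-yl 4-methoxybenzoate
Conditions: PPh3, DIAD, toluene, 0 °C to rt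
Reagents that add atoms: none
Why: Mitsunobu esterification, in which the anisate should displace the alkoxyphosphonium group at the secondary C6 by SN2 with inversion (β-OH to α-ester) while the tertiary C4 hydroxyl stays inert.

**Step 13**
Reactants: 17 4β-hydroxy-5αH-dauc-8-en-6α-yl 4-methoxybenzoate
Product: 18 8α,9α-epoxy-4β-hydroxy-5αH-daucan-6α-yl 4-methoxybenzoate (target)
Conditions: m-CPBA, NaHCO3, CH2Cl2, 0 °C
Reagents that add atoms: 3-chloroperbenzoic acid, O=C(OO)c1cccc(Cl)c1
Why: Prilezhaev epoxidation of the only alkene, where the peracid should approach the α face of the trans-fused seven-membered ring, opposite to the β angular methyl on C1, to give the 8α,9α-epoxide.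

**Compound list**
1 | 3-methylcyclopent-2-en-1-one | CC1=CC(=O)CC1 | starting material
2 | (R)-3-ethenyl-3-methylcyclopentan-1-one | C=C[C@]1(C)CCC(=O)C1 | intermediate
3 | (4S)-4-ethenyl-4-methyl-2-(phenylsulfonyl)cyclopentan-1-one (epimers/enol at C2) | C=C[C@]1(C)CC(S(=O)(=O)c2ccccc2)C(=O)C1 | intermediate
4 | (E)-but-2-enal (crotonaldehyde) | C/C=C/C=O | starting material
5 | (3R)-3-[(1S,4S)-4-ethenyl-4-methyl-2-oxo-1-(phenylsulfonyl)cyclopentyl]butanal | O=CC[C@@H](C)[C@@]1(S(=O)(=O)c2ccccc2)C[C@@](C)(C=C)CC1=O | intermediate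
6 | (1S,2R,4R,5S,6S)-6-ethenyl-4-hydroxy-2,6-dimethyl-1-(phenylsulfonyl)bicyclo[3.2.1]octan-8-one (hydroxyl axial and syn to C8, vinyl endo) | O=C1[C@]2(S(=O)(=O)c3ccccc3)C[C@@](C)(C=C)[C@H]1[C@H](O)C[C@H]2C | intermediate
7 | methyl (1S,2S,5R,7R)-2-ethenyl-7-hydroxy-2,5-dimethyl-4-(phenylsulfonyl)cycloheptane-1-carboxylate (epimers at C4) | COC(=O)[C@@H]1[C@H](O)C[C@@H](C)C(S(=O)(=O)c2ccccc2)C[C@@]1(C)C=C | intermediate
8 | methyl (1S,2S,5R,7R)-7-[(tert-butyldimethylsilyl)oxy]-2-ethenyl-2,5-dimethyl-4-(phenylsulfonyl)cycloheptane-1-carboxylate | COC(=O)[C@@H]1[C@H](O[Si](C)(C)C(C)(C)C)C[C@@H](C)C(S(=O)(=O)c2ccccc2)C[C@@]1(C)C=C | intermediate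
9 | (1S,2S,5R,7R)-7-[(tert-butyldimethylsilyl)oxy]-2-ethenyl-2,5-dimethyl-4-(phenylsulfonyl)cycloheptane-1-carbaldehyde | O=C[C@@H]1[C@H](O[Si](C)(C)C(C)(C)C)C[C@@H](C)C(S(=O)(=O)c2ccccc2)C[C@@]1(C)C=C | intermediate
10 | (3aR,6R,8R,8aS)-8-[(tert-butyldimethylsilyl)oxy]-3a,6-dimethyl-5-(phenylsulfonyl)octahydroazulen-1(2H)-one (trans-fused) | O=C1CC[C@]2(C)CC(S(=O)(=O)c3ccccc3)[C@H](C)C[C@@H](O[Si](C)(C)C(C)(C)C)[C@@H]12 | intermediate
11 | 6β-[(tert-butyldimethylsilyl)oxy]-9ξ-(phenylsulfonyl)-5αH,8βH-daucan-4β-ol | CC(C)[C@]1(O)CC[C@]2(C)CC(S(=O)(=O)c3ccccc3)[C@H](C)C[C@@H](O[Si](C)(C)C(C)(C)C)[C@@H]12 | intermediate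
12 | 6β-[(tert-butyldimethylsilyl)oxy]-4β-hydroxy-5αH,8βH-daucan-9-one | CC(C)[C@]1(O)CC[C@]2(C)CC(=O)[C@H](C)C[C@@H](O[Si](C)(C)C(C)(C)C)[C@@H]12 | intermediate
13 | 6β-[(tert-butyldimethylsilyl)oxy]-4β-hydroxy-5αH-dauc-8-en-9-yl trifluoromethanesulfonate | CC(C)[C@]1(O)CC[C@]2(C)CC(OS(=O)(=O)C(F)(F)F)=C(C)C[C@@H](O[Si](C)(C)C(C)(C)C)[C@@H]12 | intermediate
14 | 6β-[(tert-butyldimethylsilyl)oxy]-5αH-dauc-8-en-4β-ol | CC(C)[C@]1(O)CC[C@]2(C)CC=C(C)C[C@@H](O[Si](C)(C)C(C)(C)C)[C@@H]12 | intermediate
15 | 5αH-dauc-8-ene-4β,6β-diol (6-epi-jaeschkeanadiol) | CC(C)[C@]1(O)CC[C@]2(C)CC=C(C)C[C@@H](O)[C@@H]12 | intermediate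
16 | 4-methoxybenzoic acid | COc1ccc(cc1)C(=O)O | starting material
17 | 4β-hydroxy-5αH-dauc-8-en-6α-yl 4-methoxybenzoate | COc1ccc(C(=O)O[C@H]2CC(C)=CC[C@@]3(C)CC[C@@](O)(C(C)C)[C@H]23)cc1 | intermediate
18 | 8α,9α-epoxy-4β-hydroxy-5αH-daucan-6α-yl 4-methoxybenzoate | COc1ccc(C(=O)O[C@H]2C[C@@]3(C)O[C@H]3C[C@@]3(C)CC[C@@](O)(C(C)C)[C@H]23)cc1 | target

**Step count and risks**
Total steps: 13. Longest linear sequence: 13 steps (from 1).

Steps most likely to fail:

Step 3. The enolate face may be controlled incompletely in the conjugate addition, and the β-hydroxy ester may lose water under the basic methanolysis. Fallback, setting out from 3 and 4: the Michael addition is run as in step 3, but the mixture is then treated with catalytic DBU in CH2Cl2 without methanol, so that the sequence stops at the bicyclic ketol 6, which is isolated and freed from diastereomers by chromatography. Silylation (TBSOTf, 2,6-lutidine) should give the silyl ether of the bicyclic ketol F1. NaOMe in MeOH at 0 °C then cleaves the bridging ketone of the protected compound, and the route is rejoined at 8.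

Step 12. The SN2 displacement at the hindered C6 carbinol may fail or give elimination, so that no inversion takes place. Fallback, setting out from 15: oxidation with 1,1,1-triacetoxy-1,1-dihydro-1,2-benziodoxol-3(1H)-one (buffered with NaHCO3) should give 4β-hydroxy-5αH-dauc-8-en-6-one F4. Hydroxyl-directed reduction with Me4NBH(OAc)3 in MeCN/AcOH at −20 °C should deliver hydride from the β face under control of the C4 hydroxyl and give 5αH-dauc-8-ene-4β,6α-diol (jaeschkeanadiol) F5. Acylation of the secondary hydroxyl with 4-methoxybenzoyl chloride, DMAP and pyridine rejoins the route at 17.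

Step 9. Proton removal may occur on the wrong side of the ketone (C10 instead of C8) and give the regioisomeric enol triflate. Fallback, setting out from 12: equilibrating silylation (Me3SiI, (Me3Si)2NH, pentane, rt) should give the more substituted silyl enol ether, with the tertiary hydroxyl also silylated, the bis(trimethylsilyl) compound F2. MeLi in THF regenerates the C8 enolate regiospecifically, and PhNTf2 then gives the enol triflate trimethylsilyl ether F3. Citric acid in MeOH removes the tertiary trimethylsilyl group, and the route is rejoined at 13.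

**Further compounds**
F1 | step 3 | (1S,2R,4R,5S,6S)-4-[(tert-butyldimethylsilyl)oxy]-6-ethenyl-2,6-dimethyl-1-(phenylsulfonyl)bicyclo[3.2.1]octan-8-one | O=C1[C@]2(S(=O)(=O)c3ccccc3)C[C@@](C)(C=C)[C@H]1[C@H](O[Si](C)(C)C(C)(C)C)C[C@H]2C
F2 | step 9 | 6β-[(tert-butyldimethylsilyl)oxy]-4β,9-bis[(trimethylsilyl)oxy]-5αH-dauc-8-ene | CC(C)[C@]1(O[Si](C)(C)C)CC[C@]2(C)CC(O[Si](C)(C)C)=C(C)C[C@@H](O[Si](C)(C)C(C)(C)C)[C@@H]12
F3 | step 9 | 6β-[(tert-butyldimethylsilyl)oxy]-4β-[(trimethylsilyl)oxy]-5αH-dauc-8-en-9-yl trifluoromethanesulfonate | CC(C)[C@]1(O[Si](C)(C)C)CC[C@]2(C)CC(OS(=O)(=O)C(F)(F)F)=C(C)C[C@@H](O[Si](C)(C)C(C)(C)C)[C@@H]12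
F4 | step 12 | 4β-hydroxy-5αH-dauc-8-en-6-one | CC(C)[C@]1(O)CC[C@]2(C)CC=C(C)CC(=O)[C@@H]12
F5 | step 12 | 5αH-dauc-8-ene-4β,6α-diol (jaeschkeanadiol) | CC(C)[C@]1(O)CC[C@]2(C)CC=C(C)C[C@H](O)[C@@H]12
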